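The feature exploited is the array benzene ring–C1H2–C2H(OAc)–C3H2: C1 and C2 are read as a vinyl group on boron, so both aryl–C1 and C2–C3 are cut, with boron marking the place of the C2 oxygen. One palladium-catalysed conjunctive coupling of a vinylboron ate complex with an aryl triflate makes these two C–C bonds and the C2 stereocentre under ligand control; no ring is closed. The precursor is the ate complex of vinylboronic pinacol ester and (S)-6-(benzyloxy)undecyllithium, met by 3-(benzyloxy)-5-methoxyphenyl triflate. Both hydroxyls travel as benzyl ethers, so a single hydrogenolysis ends the synthesis after C–B oxidation and acetylation.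

Key step: step 7

Numbering used: C1 is the benzylic CH2, C2 the acetoxy-bearing carbon, C3–C7 the methylene run, C8 the carbinol carbon, C9–C13 the pentyl end; the target is (2R,8S).

Assumption: the (Sp,Sp) ligand is taken to give (R)-1,2-diarylethanols with aryl migrating groups, which for an alkyl migrating group is labelled 2S, so the (Rp,Rp) antipode is specified for 2R; the sense is to be checked by Mosher ester analysis of alcohol 15, and the other antipode is used unchanged if it proves opposite.

Step 1
Reactants: 1 5-methoxyresorcinol
Product: 2 3-(benzyloxy)-5-methoxyphenol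
Conditions: 1 (3 equiv), BnBr (1 equiv), K2CO3 (1 equiv), DMF, 0 °C → rt; excess 1 recovered
Reagents that add atoms: benzyl bromide, BrCc1ccccc1
Why: Williamson etherification of one phenoxide, in which the excess of diol should favour monoalkylation, the mono-ether being separated from bis-ether and recovered diol by chromatography.

Step 2
Reactants: 2 3-(benzyloxy)-5-methoxyphenol
Product: 3 3-(benzyloxy)-5-methoxyphenyl trifluoromethanesulfonate
Conditions: Tf2O (1.2 equiv), pyridine (2 equiv), CH2Cl2, 0 °C
Reagents that add atoms: trifluoromethanesulfonic anhydride, O=S(=O)(OS(=O)(=O)C(F)(F)F)C(F)(F)F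
Why: O-sulfonylation of the remaining phenol is a standard aryl triflate formation that leaves both ethers untouched.

Step 3
Reactants: 4 racemic 1,2-epoxyheptane
Product: 5 (S)-1,2-epoxyheptane
Conditions: (S,S)-(salen)Co(OAc) (0.5 mol%; salen = N,N'-bis(3,5-di-tert-butylsalicylidene)-1,2-cyclohexanediaminate, trivalent cobalt), H2O (0.55 equiv), neat, 0 °C → rt; distillation
Reagents that add atoms: none
Why: Hydrolytic kinetic resolution, in which the chiral salen–cobalt catalyst should hydrolyse the R epoxide much faster, so that the S epoxide remains in high enantiomeric purity and supplies the stereocentre that becomes C8.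

Step 4
Reactants: 5 (S)-1,2-epoxyheptane; 6 1-bromo-4-chlorobutane
Product: 8 (S)-1-chloroundecan-6-ol, via 4-chlorobutylmagnesium bromide 7 (not isolated)
Conditions: 6 (1.5 equiv), Mg, THF, rt; then CuI (10 mol%), 5, THF, −30 → 0 °C; aq. NH4Cl
Reagents that add atoms: none
Why: Magnesium inserts into C–Br in preference to C–Cl, and the copper-catalysed Grignard opening of the terminal epoxide (SN2 at the CH2 carbon) leaves the stereocentre untouched, so the S configuration is carried into 8.

Step 5
Reactants: 8 (S)-1-chloroundecan-6-ol
Product: 9 (S)-6-(benzyloxy)-1-chloroundecane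
Conditions: benzyl 2,2,2-trichloroacetimidate (1.5 equiv), TfOH (5 mol%), CH2Cl2/cyclohexane, 0 °C → rt
Reagents that add atoms: benzyl 2,2,2-trichloroacetimidate, N=C(OCc1ccccc1)C(Cl)(Cl)Cl
Why: Acid-catalysed benzyl transfer from the trichloroacetimidate etherifies the secondary alcohol without base, so the primary chloride is not displaced and the C–O bond at the stereocentre is not broken.

Step 6
Reactants: 9 (S)-6-(benzyloxy)-1-chloroundecane
Product: 10 (S)-6-(benzyloxy)-1-iodoundecane
Conditions: NaI (5 equiv), NaHCO3 (cat.), butan-2-one, reflux
Reagents that add atoms: sodium iodide, [Na+].[I-]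
Why: Finkelstein halide exchange (SN2 at the primary carbon, driven by precipitation of NaCl) should give the iodide needed for clean lithium exchange, the benzyl ether and the remote stereocentre being inert.

Step 7
Reactants: 10 (S)-6-(benzyloxy)-1-iodoundecane; 11 vinylboronic acid pinacol ester; 3 3-(benzyloxy)-5-methoxyphenyl trifluoromethanesulfonate
Product: 14 2-[(2R,8S)-8-(benzyloxy)-1-[3-(benzyloxy)-5-methoxyphenyl]tridecan-2-yl]-4,4,5,5-tetramethyl-1,3,2-dioxaborolane, via (S)-6-(benzyloxy)undecyllithium 12 (not isolated), via lithium vinylboronate ate complex 13 (not isolated)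
Conditions: 10 (1.0 equiv), t-BuLi (2.0 equiv), pentane/Et2O 3:2, −78 °C; 11 (1.0 equiv), −78 °C → rt; solvent exchange to THF; KOTf (2 equiv), rt, cannula filtration; 3 (1.1 equiv), Pd(OAc)2 (2 mol%), (Rp,Rp)-1,1'-bis[bis(4-methoxy-3,5-dimethylphenyl)phosphino]-2,2'-bis[(S)-α-(dimethylamino)benzyl]ferrocene (2.4 mol%, Mandyphos type), THF, 60 °C
Reagents that add atoms: none
Why: Iodine–lithium exchange (two equivalents of t-BuLi, the second destroying tert-butyl iodide) gives primary alkyllithium 12 far faster than any benzylic deprotonation at −78 °C, and 12 adds to the vacant boron orbital of 11 to give four-coordinate boronate 13. Zerovalent palladium formed from Pd(OAc)2 and the bisphosphine inserts into the C–OTf bond of 3; the cationic divalent arylpalladium binds the vinyl group of 13, which triggers a 1,2-shift of the alkyl group from boron to the boron-bearing carbon anti to the metal while palladium bonds to the terminal carbon, and reductive elimination then makes aryl–C1. The closest known reaction type is the enantioselective palladium-catalysed conjunctive cross-coupling of vinylboron ate complexes with aryl triflates in which an alkyl group migrates. No ring is closed; two skeletal bonds (aryl–C1 and C2–C3) and one stereocentre are formed. The C2 stereocentre is set by the chiral bisphosphine, which decides the alkene face that arylpalladium binds; the remote C8 centre has no say, so the outcome is catalyst-controlled and 2R is expected with the ligand antipode named. The step needs the metallate shift to win over direct vinyl or alkyl transfer to palladium and over β-hydride elimination, which the wide-bite-angle ligand and a halide-free cationic palladium should secure: the triflate electrophile brings no halide, and the iodide from the exchange is precipitated as KI with KOTf (KI being far less soluble in THF than LiI or NaI) and filtered off before the catalyst is added.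

Step 8
Reactants: 14 2-[(2R,8S)-8-(benzyloxy)-1-[3-(benzyloxy)-5-methoxyphenyl]tridecan-2-yl]-4,4,5,5-tetramethyl-1,3,2-dioxaborolane
Product: 15 (2R,8S)-8-(benzyloxy)-1-[3-(benzyloxy)-5-methoxyphenyl]tridecan-2-ol
Conditions: 30% H2O2, 3 M NaOH, THF, 0 °C → rt
Reagents that add atoms: hydrogen peroxide, OO
Why: Stereospecific boronate oxidation, in which hydroperoxide adds to boron and C2 migrates from boron to oxygen with retention, so 2R of the alcohol follows from 2R of the boronate while the benzyl ethers are inert to alkaline peroxide.

Step 9
Reactants: 15 (2R,8S)-8-(benzyloxy)-1-[3-(benzyloxy)-5-methoxyphenyl]tridecan-2-ol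
Product: 16 (2R,8S)-8-(benzyloxy)-1-[3-(benzyloxy)-5-methoxyphenyl]tridecan-2-yl acetate
Conditions: Ac2O (2 equiv), pyridine, DMAP (cat.), CH2Cl2, rt
Reagents that add atoms: acetic anhydride, CC(=O)OC(C)=O
Why: DMAP-catalysed acylation of the only free hydroxyl (C2–OH) should be clean and touches no stereocentre.

Step 10
Reactants: 16 (2R,8S)-8-(benzyloxy)-1-[3-(benzyloxy)-5-methoxyphenyl]tridecan-2-yl acetate
Product: 17 (2R,8S)-8-hydroxy-1-(3-hydroxy-5-methoxyphenyl)tridecan-2-yl acetate
Conditions: H2 (1 atm), 20% Pd(OH)2/C, EtOAc/EtOH, rt
Reagents that add atoms: none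
Why: Catalytic hydrogenolysis should cleave the aryl and the secondary alkyl benzyl ether in one operation, while the non-benzylic C2 acetate, the methyl ether and both stereocentres are inert under neutral conditions.

Compound list
1 | 5-methoxyresorcinol (5-methoxybenzene-1,3-diol) | COc1cc(O)cc(O)c1 | starting material
2 | 3-(benzyloxy)-5-methoxyphenol | COc1cc(O)cc(OCc2ccccc2)c1 | intermediate
3 | 3-(benzyloxy)-5-methoxyphenyl trifluoromethanesulfonate | COc1cc(OCc2ccccc2)cc(OS(=O)(=O)C(F)(F)F)c1 | intermediate
4 | racemic 1,2-epoxyheptane (2-pentyloxirane) | CCCCCC1CO1 | starting material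
5 | (S)-1,2-epoxyheptane | CCCCC[C@H]1CO1 | intermediate
6 | 1-bromo-4-chlorobutane | ClCCCCBr | starting material
7 | 4-chlorobutylmagnesium bromide (not isolated) | ClCCCC[Mg]Br | intermediate
8 | (S)-1-chloroundecan-6-ol | CCCCC[C@H](O)CCCCCCl | intermediate
9 | (S)-6-(benzyloxy)-1-chloroundecane | CCCCC[C@H](OCc1ccccc1)CCCCCCl | intermediate
10 | (S)-6-(benzyloxy)-1-iodoundecane | CCCCC[C@H](OCc1ccccc1)CCCCCI | intermediate
11 | vinylboronic acid pinacol ester (4,4,5,5-tetramethyl-2-vinyl-1,3,2-dioxaborolane) | C=CB1OC(C)(C)C(C)(C)O1 | starting material
12 | (S)-6-(benzyloxy)undecyllithium (not isolated) | CCCCC[C@H](OCc1ccccc1)CCCCC[Li] | intermediate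
13 | lithium [(S)-6-(benzyloxy)undecyl](vinyl)(pinacolato)borate, the ate complex (not isolated) | CCCCC[C@H](OCc1ccccc1)CCCCC[B-]1(C=C)OC(C)(C)C(C)(C)O1.[Li+] | intermediate
14 | 2-[(2R,8S)-8-(benzyloxy)-1-[3-(benzyloxy)-5-methoxyphenyl]tridecan-2-yl]-4,4,5,5-tetramethyl-1,3,2-dioxaborolane | CCCCC[C@H](OCc1ccccc1)CCCCC[C@H](Cc1cc(OCc2ccccc2)cc(OC)c1)B1OC(C)(C)C(C)(C)O1 | intermediate
15 | (2R,8S)-8-(benzyloxy)-1-[3-(benzyloxy)-5-methoxyphenyl]tridecan-2-ol | CCCCC[C@H](OCc1ccccc1)CCCCC[C@H](Cc1cc(OCc2ccccc2)cc(OC)c1)O | intermediate
16 | (2R,8S)-8-(benzyloxy)-1-[3-(benzyloxy)-5-methoxyphenyl]tridecan-2-yl acetate | CCCCC[C@H](OCc1ccccc1)CCCCC[C@H](Cc1cc(OCc2ccccc2)cc(OC)c1)OC(C)=O | intermediate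
17 | (2R,8S)-8-hydroxy-1-(3-hydroxy-5-methoxyphenyl)tridecan-2-yl acetate | CCCCC[C@H](O)CCCCC[C@H](Cc1cc(O)cc(OC)c1)OC(C)=O | target

Total step count: 10 steps.
Longest linear sequence: 8 steps (steps 3 to 10, from racemic 1,2-epoxyheptane); the aryl triflate is a two-step branch (steps 1 and 2) that joins at step 7.

Steps most likely to fail

Step 7. The process at risk is inhibition of the cationic arylpalladium intermediate by iodide left over from the lithium exchange, which would stall turnover or divert the ate complex to plain vinyl transfer; an exchange that is not clean would also leave the ate complex incomplete. The fallback sets out from iodide 10 and assembles the same ate complex with the polarity of its two partners reversed and without any halide. Exchange of 10 with t-BuLi at −78 °C and trapping with 2-isopropoxy-4,4,5,5-tetramethyl-1,3,2-dioxaborolane should give 2-[(S)-6-(benzyloxy)undecyl]-4,4,5,5-tetramethyl-1,3,2-dioxaborolane F1, which is chromatographed and so freed of lithium salts. Vinyllithium F2, made from Sn(CH=CH2)4 and n-BuLi in pentane and washed as the precipitated solid, is then added to F1 in Et2O. This comes back to the route at ate complex 13, which is coupled with 3 under the palladium conditions of step 7 without KOTf.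

Step 1. The process at risk is over-alkylation to the bis-ether together with C-benzylation of the electron-rich ring, which erodes the mono-ether. The fallback sets out from 1: exhaustive O-benzylation (BnBr in excess, K2CO3, DMF) should give 1,3-bis(benzyloxy)-5-methoxybenzene F3. One benzyl group is then removed by nucleophilic dealkylation with NaSEt in DMF at about 100 °C. This cleavage is self-limiting, because the phenoxide formed makes loss of a second aryloxide much slower. The fallback comes back to the route at 2.

Step 4. The process at risk is loss of the bifunctional Grignard reagent through Wurtz-type self-coupling during its formation, or diversion of the epoxide to a halohydrin by magnesium halide, either of which would give poor conversion. The fallback sets out from epoxide 5 and introduces the terminal halide by alkene functionalisation instead. Commercial but-3-enylmagnesium bromide with CuI (cat.) in THF should open 5 to (S)-undec-1-en-6-ol F4. Benzylation with NaH and BnBr in THF/DMF gives (S)-6-(benzyloxy)undec-1-ene F5. Hydroboration with 9-borabicyclo[3.3.1]nonane gives 9-[(S)-6-(benzyloxy)undecyl]-9-borabicyclo[3.3.1]nonane F6, which is oxidised in the same flask with NaOH/H2O2 to (S)-6-(benzyloxy)undecan-1-ol F7. Appel iodination (I2, PPh3, imidazole, CH2Cl2) then comes back to the route at iodide 10.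

Further compounds
F1 | step 7 | 2-[(S)-6-(benzyloxy)undecyl]-4,4,5,5-tetramethyl-1,3,2-dioxaborolane | CCCCC[C@H](OCc1ccccc1)CCCCCB1OC(C)(C)C(C)(C)O1
F2 | step 7 | vinyllithium | [Li]C=C
F3 | step 1 | 1,3-bis(benzyloxy)-5-methoxybenzene | COc1cc(OCc2ccccc2)cc(OCc2ccccc2)c1
F4 | step 4 | (S)-undec-1-en-6-ol | CCCCC[C@H](O)CCCC=C
F5 | step 4 | (S)-6-(benzyloxy)undec-1-ene | CCCCC[C@H](OCc1ccccc1)CCCC=C
F6 | step 4 | 9-[(S)-6-(benzyloxy)undecyl]-9-borabicyclo[3.3.1]nonane | CCCCC[C@H](OCc1ccccc1)CCCCCB1C2CCCC1CCC2
F7 | step 4 | (S)-6-(benzyloxy)undecan-1-ol | CCCCC[C@H](OCc1ccccc1)CCCCCO
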